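**Plan**

1. Retrosynthesis: the 7,8' biaryl bond is cut first (Suzuki–Miyaura). The nitrogen ring is then opened at C1–C8a and at C4–C3, which leaves a benzylic phosphate arene and N-vinylacetamide; the amide carries C1, N, C3 and both C-methyl carbons.
2. Enabling feature: C8a is the ring carbon para to O6 and ortho to O8 and stands 1,3 to benzylic C4. The C3(Me)–N=C1(Me) unit can be charged both ways: acyl carbon C1 is an electrophile after amide activation, vinyl carbon C3 a nucleophile after hydrocupration (2-azaallyl copper). This permits a formal (3+3) annulation.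
3. Forward order: naphthalene ring by Stobbe condensation and Friedel–Crafts closure (steps 1–6); desymmetrised resorcinol ester to the benzylic phosphate (steps 7–10); nitrogen ring in one flask (step 11); biaryl bond (step 12); desilylation (step 13).
4. Stereochemistry: C3 (S) comes from the chiral bisphosphine on copper in step 11.
5. Helpers: the bulky silyl ether on O6 (protection and site control at C8a) and the benzylic phosphate (leaving group); both are gone by the end.

Key step: step 11

Assumption: the target structure fixes only C3 (S); the 7,8' axis is left open, is not controlled, and the product is taken as the rotamer mixture that the coupling gives.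

**Route**

Step 1
Reactants: 1 2-bromo-5-methoxybenzaldehyde; 2 diethyl succinate
Product: 3 (E)-4-(2-bromo-5-methoxyphenyl)-3-(ethoxycarbonyl)but-3-enoic acid
Conditions: KOtBu, tBuOH, reflux; aq. HCl
Reagents that add atoms: none
Why: Stobbe condensation, in which the succinate enolate adds to the aldehyde and the paraconate lactone opens by elimination to the (E)-arylidene half-ester, the geometry that places the CH2CO2H arm cis to the aryl ring for the next closure.

Step 2
Reactants: 3 (E)-4-(2-bromo-5-methoxyphenyl)-3-(ethoxycarbonyl)but-3-enoic acid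
Product: 4 ethyl 4-acetoxy-8-bromo-5-methoxy-2-naphthoate
Conditions: Ac2O, NaOAc, reflux
Reagents that add atoms: acetic anhydride, CC(=O)OC(C)=O
Why: Intramolecular Friedel–Crafts acylation through the mixed anhydride should close the ring at the only free ortho position (ortho to OMe, the para position carrying Br), and the naphthol is trapped as its acetate as is usual for Stobbe half-esters.

Step 3
Reactants: 4 ethyl 4-acetoxy-8-bromo-5-methoxy-2-naphthoate
Product: 6 ethyl 8-bromo-5-methoxy-4-(triisopropylsilyloxy)-2-naphthoate, via naphthol ester 5 (not isolated)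
Conditions: K2CO3 (cat.), EtOH, rt; then iPr3SiOTf, 2,6-lutidine, CH2Cl2, 0 °C
Reagents that add atoms: triisopropylsilyl trifluoromethanesulfonate, CC(C)[Si](OS(=O)(=O)C(F)(F)F)(C(C)C)C(C)C
Why: Base-catalysed transesterification removes the aryl acetate without changing the ethyl ester, and O-silylation of the hindered peri-naphthol with the silyl triflate gives an ether that should survive hydride, palladium and base and fall to fluoride at the end.

Step 4
Reactants: 6 ethyl 8-bromo-5-methoxy-4-(triisopropylsilyloxy)-2-naphthoate
Product: 7 [8-bromo-5-methoxy-4-(triisopropylsilyloxy)naphthalen-2-yl]methanol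
Conditions: iBu2AlH, CH2Cl2, −78 to 0 °C
Reagents that add atoms: none
Why: Hydride reduction of the ester to the primary alcohol, with the aryl bromide and the aryl silyl ether inert at low temperature.

Step 5
Reactants: 7 [8-bromo-5-methoxy-4-(triisopropylsilyloxy)naphthalen-2-yl]methanol
Product: 9 (5-bromo-8-methoxy-3-methylnaphthalen-1-yl)oxy-triisopropylsilane, via mesylate 8 (not isolated)
Conditions: MsCl, Et3N, THF, 0 °C; then LiBHEt3, 0 °C to rt
Reagents that add atoms: none
Why: Sulfonylation followed by SN2 hydride displacement deoxygenates the naphthylmethyl alcohol to the C-methyl group, and the aryl bromide should not be reduced under these conditions.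

Step 6
Reactants: 9 (5-bromo-8-methoxy-3-methylnaphthalen-1-yl)oxy-triisopropylsilane
Product: 10 2-[4-methoxy-7-methyl-5-(triisopropylsilyloxy)naphthalen-1-yl]-4,4,5,5-tetramethyl-1,3,2-dioxaborolane
Conditions: B2pin2, Pd(dppf)Cl2 (cat.), KOAc, dioxane, 90 °C
Reagents that add atoms: bis(pinacolato)diboron, CC1(C)OB(OC1(C)C)B1OC(C)(C)C(C)(C)O1
Why: Miyaura borylation of the unhindered naphthyl bromide gives the pinacol boronate that serves as nucleophile in the biaryl coupling.

Step 7
Reactants: 11 methyl 4-bromo-3,5-dihydroxybenzoate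
Product: 12 methyl 4-bromo-3-hydroxy-5-methoxybenzoate
Conditions: MeI (1 equiv), K2CO3 (1 equiv), DMF, rt
Reagents that add atoms: iodomethane, CI
Why: Williamson etherification with one equivalent of electrophile desymmetrises the symmetric resorcinol statistically, and the mono-ether should be separable from diol and diether, which are recycled.

Step 8
Reactants: 12 methyl 4-bromo-3-hydroxy-5-methoxybenzoate
Product: 13 methyl 4-bromo-3-methoxy-5-(triisopropylsilyloxy)benzoate
Conditions: iPr3SiCl, imidazole, DMF, rt
Reagents that add atoms: chlorotriisopropylsilane, CC(C)[Si](Cl)(C(C)C)C(C)C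
Why: O-Silylation of the remaining phenol installs a bulky donor group whose size later shields the adjacent ring carbon (future C5), so that electrophilic attack should go to the carbon para to it (future C8a).

Step 9
Reactants: 13 methyl 4-bromo-3-methoxy-5-(triisopropylsilyloxy)benzoate
Product: 14 [4-bromo-3-methoxy-5-(triisopropylsilyloxy)phenyl]methanol
Conditions: iBu2AlH, CH2Cl2, −78 to 0 °C
Reagents that add atoms: none
Why: Hydride reduction of the benzoate to the benzyl alcohol, with the aryl bromide and both ethers stable.

Step 10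
Reactants: 14 [4-bromo-3-methoxy-5-(triisopropylsilyloxy)phenyl]methanol
Product: 15 [4-bromo-3-methoxy-5-(triisopropylsilyloxy)phenyl]methyl diethyl phosphate
Conditions: ClP(O)(OEt)2, Et3N, DMAP (cat.), CH2Cl2, 0 °C
Reagents that add atoms: diethyl chlorophosphate, CCOP(=O)(Cl)OCC
Why: O-Phosphorylation gives a benzylic phosphate, a leaving group that organocopper nucleophiles displace readily but that should survive the acidic first stage of step 11 and react only slowly with a neutral imine nitrogen.

Step 11
Reactants: 15 [4-bromo-3-methoxy-5-(triisopropylsilyloxy)phenyl]methyl diethyl phosphate; 16 N-vinylacetamide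
Product: 19 (3S)-7-bromo-8-methoxy-1,3-dimethyl-6-(triisopropylsilyloxy)-3,4-dihydroisoquinoline, via nitrilium triflate 17 (not isolated), via N-vinyl ketimine 18 (not isolated)
Conditions: Tf2O, 2-fluoropyridine, CH2Cl2, −78 to 0 °C; then LiOtBu, Cu(OAc)2 (cat.), Ph-BPE (cat.), (MeO)2MeSiH, THF, 0 °C to rt
Reagents that add atoms: none
Why: Proposed new method: Tf2O and 2-fluoropyridine convert 16 into the N-vinylnitrilium ion 17, whose carbon is attacked by C8a of 15 (para to the silyloxy group, ortho to OMe), and loss of the ring proton gives the N-vinyl ketimine 18, which forms C1–C8a. After neutralisation, the ligated copper hydride adds across the N-vinyl C=C with H going to the terminal carbon (the future C3 methyl) and copper to the carbon next to nitrogen, and the resulting 2-azaallyl copper species displaces the benzylic phosphate in a 6-exo-tet closure that forms C4–C3 and completes the nitrogen ring with C1=N already at the imine level. The closest known reaction types are arene attack on a nitrilium carbon made by amide activation (Bischler–Napieralski and Houben–Hoesch chemistry) for the first stage, and copper hydride addition to 2-azadienes with trapping by carbon electrophiles together with copper hydride hydroalkylation of alkenes by a tethered alkyl electrophile for the second; the two have not been joined, nor run on an N-vinyl aryl methyl ketimine with a benzylic phosphate. C3 is the only new stereocenter and is set under catalyst control by the C2-symmetric bisphosphine on copper in the hydrocupration–alkylation sequence, the ligand enantiomer that gives 3S being fixed in a model run. The step needs C8a over C5 in the arylation (secured by the bulk of the silyl ether beside C5 and by para-silyloxy activation of C8a), C3 over C1 in the alkylation (attack through C1 would require a four-membered ring), and hydrocupration faster than N-alkylation of the ketimine, reduction of the C–O bond or reduction of the product imine (favoured by the phosphate leaving group, low temperature and limited silane).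

Step 12
Reactants: 19 (3S)-7-bromo-8-methoxy-1,3-dimethyl-6-(triisopropylsilyloxy)-3,4-dihydroisoquinoline; 10 2-[4-methoxy-7-methyl-5-(triisopropylsilyloxy)naphthalen-1-yl]-4,4,5,5-tetramethyl-1,3,2-dioxaborolane
Product: 20 (3S)-8-methoxy-7-[4-methoxy-7-methyl-5-(triisopropylsilyloxy)naphthalen-1-yl]-1,3-dimethyl-6-(triisopropylsilyloxy)-3,4-dihydroisoquinoline
Conditions: Pd(OAc)2 (cat.), SPhos, K3PO4, toluene/H2O, 100 °C
Reagents that add atoms: none
Why: Suzuki–Miyaura coupling with a bulky electron-rich biarylphosphine should forge the hindered 7,8' bond, the axis forming without control and C3 remaining untouched under the mildly basic conditions.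

Step 13
Reactants: 20 (3S)-8-methoxy-7-[4-methoxy-7-methyl-5-(triisopropylsilyloxy)naphthalen-1-yl]-1,3-dimethyl-6-(triisopropylsilyloxy)-3,4-dihydroisoquinoline
Product: 21 (3S)-7-(5-hydroxy-4-methoxy-7-methylnaphthalen-1-yl)-8-methoxy-1,3-dimethyl-3,4-dihydroisoquinolin-6-ol
Conditions: Bu4NF, THF, 0 °C to rt; aq. NH4Cl
Reagents that add atoms: none
Why: Fluoride-induced desilylation frees the phenol and the naphthol and should leave the methyl ethers, the imine and C3 unchanged.

**Compound list**

1 | 2-bromo-5-methoxybenzaldehyde | O=Cc1cc(OC)ccc1Br | starting material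
2 | diethyl succinate | CCOC(=O)CCC(=O)OCC | starting material
3 | (E)-4-(2-bromo-5-methoxyphenyl)-3-(ethoxycarbonyl)but-3-enoic acid | OC(=O)C/C(=C\c1cc(OC)ccc1Br)C(=O)OCC | intermediate
4 | ethyl 4-acetoxy-8-bromo-5-methoxy-2-naphthoate | CCOC(=O)c1cc(OC(C)=O)c2c(OC)ccc(Br)c2c1 | intermediate
5 | ethyl 8-bromo-4-hydroxy-5-methoxy-2-naphthoate | CCOC(=O)c1cc(O)c2c(OC)ccc(Br)c2c1 | intermediate
6 | ethyl 8-bromo-5-methoxy-4-(triisopropylsilyloxy)-2-naphthoate | CCOC(=O)c1cc(O[Si](C(C)C)(C(C)C)C(C)C)c2c(OC)ccc(Br)c2c1 | intermediate
7 | [8-bromo-5-methoxy-4-(triisopropylsilyloxy)naphthalen-2-yl]methanol | OCc1cc(O[Si](C(C)C)(C(C)C)C(C)C)c2c(OC)ccc(Br)c2c1 | intermediate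
8 | [8-bromo-5-methoxy-4-(triisopropylsilyloxy)naphthalen-2-yl]methyl methanesulfonate | CS(=O)(=O)OCc1cc(O[Si](C(C)C)(C(C)C)C(C)C)c2c(OC)ccc(Br)c2c1 | intermediate
9 | (5-bromo-8-methoxy-3-methylnaphthalen-1-yl)oxy-triisopropylsilane | Cc1cc(O[Si](C(C)C)(C(C)C)C(C)C)c2c(OC)ccc(Br)c2c1 | intermediate
10 | 2-[4-methoxy-7-methyl-5-(triisopropylsilyloxy)naphthalen-1-yl]-4,4,5,5-tetramethyl-1,3,2-dioxaborolane | Cc1cc(O[Si](C(C)C)(C(C)C)C(C)C)c2c(OC)ccc(B3OC(C)(C)C(C)(C)O3)c2c1 | intermediate
11 | methyl 4-bromo-3,5-dihydroxybenzoate | COC(=O)c1cc(O)c(Br)c(O)c1 | starting material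
12 | methyl 4-bromo-3-hydroxy-5-methoxybenzoate | COC(=O)c1cc(O)c(Br)c(OC)c1 | intermediate
13 | methyl 4-bromo-3-methoxy-5-(triisopropylsilyloxy)benzoate | COC(=O)c1cc(OC)c(Br)c(O[Si](C(C)C)(C(C)C)C(C)C)c1 | intermediate
14 | [4-bromo-3-methoxy-5-(triisopropylsilyloxy)phenyl]methanol | OCc1cc(OC)c(Br)c(O[Si](C(C)C)(C(C)C)C(C)C)c1 | intermediate
15 | [4-bromo-3-methoxy-5-(triisopropylsilyloxy)phenyl]methyl diethyl phosphate | CCOP(=O)(OCC)OCc1cc(OC)c(Br)c(O[Si](C(C)C)(C(C)C)C(C)C)c1 | intermediate
16 | N-vinylacetamide | CC(=O)NC=C | starting material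
17 | N-vinylacetonitrilium trifluoromethanesulfonate | CC#[N+]C=C.[O-]S(=O)(=O)C(F)(F)F | intermediate
18 | [4-bromo-3-methoxy-2-(1-(vinylimino)ethyl)-5-(triisopropylsilyloxy)phenyl]methyl diethyl phosphate | CCOP(=O)(OCC)OCc1cc(O[Si](C(C)C)(C(C)C)C(C)C)c(Br)c(OC)c1C(C)=NC=C | intermediate
19 | (3S)-7-bromo-8-methoxy-1,3-dimethyl-6-(triisopropylsilyloxy)-3,4-dihydroisoquinoline | COc1c2c(cc(O[Si](C(C)C)(C(C)C)C(C)C)c1Br)C[C@H](C)N=C2C | intermediate
20 | (3S)-8-methoxy-7-[4-methoxy-7-methyl-5-(triisopropylsilyloxy)naphthalen-1-yl]-1,3-dimethyl-6-(triisopropylsilyloxy)-3,4-dihydroisoquinoline | COc1c2c(cc(O[Si](C(C)C)(C(C)C)C(C)C)c1-c1ccc(OC)c3c(O[Si](C(C)C)(C(C)C)C(C)C)cc(C)cc13)C[C@H](C)N=C2C | intermediate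
21 | (3S)-7-(5-hydroxy-4-methoxy-7-methylnaphthalen-1-yl)-8-methoxy-1,3-dimethyl-3,4-dihydroisoquinolin-6-ol | COc1c2c(cc(O)c1-c1ccc(OC)c3c(O)cc(C)cc13)C[C@H](C)N=C2C | target

**Summary**

Total step count: 13. Longest linear sequence: 8 (steps 1–6, 12, 13).

Steps most likely to fail:

1. Step 11 (Proposed new method). Possible failures are N-alkylation of the ketimine nitrogen at the benzylic carbon before hydrocupration, reduction of the benzylic C–O bond or of the product imine by copper hydride, arylation at the wrong ring carbon in the first stage, or poor enantioface discrimination. The fallback uses known chemistry, sets out from 14 and comes back at 19. Alcohol 14 is converted with MsCl, Et3N and LiCl into 2-bromo-5-(chloromethyl)-1-methoxy-3-(triisopropylsilyloxy)benzene F1. Magnesium insertion (Mg, Et2O, 0 °C) gives [4-bromo-3-methoxy-5-(triisopropylsilyloxy)benzyl]magnesium chloride F2. This is added in CH2Cl2 at −48 °C to (S)-N-ethylidene-2-methylpropane-2-sulfinamide F3, itself made from (S)-2-methylpropane-2-sulfinamide, acetaldehyde and CuSO4. Addition through the six-membered magnesium chelate should give (S)-N-[(2S)-1-(4-bromo-3-methoxy-5-(triisopropylsilyloxy)phenyl)propan-2-yl]-2-methylpropane-2-sulfinamide F4. HCl in MeOH removes the auxiliary to give (2S)-1-[4-bromo-3-methoxy-5-(triisopropylsilyloxy)phenyl]propan-2-amine F5. Ac2O and Et3N give N-[(2S)-1-(4-bromo-3-methoxy-5-(triisopropylsilyloxy)phenyl)propan-2-yl]acetamide F6. Bischler–Napieralski cyclisation (Tf2O, 2-chloropyridine, CH2Cl2, −78 to 23 °C) then closes C1–C8a para to the silyloxy group and gives 19.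

2. Step 12. Possible failures are slow oxidative addition and transmetalation at a bromide flanked by two oxygen substituents, with protodeboronation of the electron-rich naphthyl boronate outrunning the coupling. The fallback is a Negishi coupling that sets out from 9 and 19 and comes back at 20. Bromide 9 undergoes bromine–lithium exchange (n-BuLi, THF, −78 °C) and transmetalation with ZnCl2 to give chloro[4-methoxy-7-methyl-5-(triisopropylsilyloxy)naphthalen-1-yl]zinc F7. This is coupled with 19 using PdCl2(IPent)(3-chloropyridine) in THF/NMP at 60 °C to give 20.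

3. Step 7. Possible failures are over-alkylation and incomplete conversion, which leave a statistical mixture that is tedious to separate. The fallback is subtractive, sets out from 11 and comes back at 12. Exhaustive methylation (excess MeI, K2CO3, acetone, reflux) gives methyl 4-bromo-3,5-dimethoxybenzoate F8. One methyl ether is then cleaved with one equivalent of BBr3 (CH2Cl2, −78 to 0 °C), the stoichiometry and the aryloxyborane formed in the first cleavage holding the reaction at the mono-phenol 12.

Further compounds
F1 | step 11 | 2-bromo-5-(chloromethyl)-1-methoxy-3-(triisopropylsilyloxy)benzene | ClCc1cc(OC)c(Br)c(O[Si](C(C)C)(C(C)C)C(C)C)c1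
F2 | step 11 | [4-bromo-3-methoxy-5-(triisopropylsilyloxy)benzyl]magnesium chloride | Cl[Mg]Cc1cc(OC)c(Br)c(O[Si](C(C)C)(C(C)C)C(C)C)c1
F3 | step 11 | (S)-N-ethylidene-2-methylpropane-2-sulfinamide | CC(C)(C)[S@](=O)/N=C/C
F4 | step 11 | (S)-N-[(2S)-1-(4-bromo-3-methoxy-5-(triisopropylsilyloxy)phenyl)propan-2-yl]-2-methylpropane-2-sulfinamide | CC(C)(C)[S@](=O)N[C@@H](C)Cc1cc(OC)c(Br)c(O[Si](C(C)C)(C(C)C)C(C)C)c1
F5 | step 11 | (2S)-1-[4-bromo-3-methoxy-5-(triisopropylsilyloxy)phenyl]propan-2-amine | N[C@@H](C)Cc1cc(OC)c(Br)c(O[Si](C(C)C)(C(C)C)C(C)C)c1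
F6 | step 11 | N-[(2S)-1-(4-bromo-3-methoxy-5-(triisopropylsilyloxy)phenyl)propan-2-yl]acetamide | CC(=O)N[C@@H](C)Cc1cc(OC)c(Br)c(O[Si](C(C)C)(C(C)C)C(C)C)c1
F7 | step 12 | chloro[4-methoxy-7-methyl-5-(triisopropylsilyloxy)naphthalen-1-yl]zinc | Cc1cc(O[Si](C(C)C)(C(C)C)C(C)C)c2c(OC)ccc([Zn]Cl)c2c1
F8 | step 7 | methyl 4-bromo-3,5-dimethoxybenzoate | COC(=O)c1cc(OC)c(Br)c(OC)c1
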